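**Plan**

- Retrosynthetic cuts: ring C of the flavone at O1–C2 (back to a diaryl ynone); then the alkyne–ring B bond; then, in one stroke, the ring B carbon–C3 bond and the O–C2 bond of the dihydrofuran; last the aryl–prenyl bond.
- Forward order: ring B phenol is ortho-prenylated, the dihydrofuran ring is annulated onto it, ring A is attached as a silylated aryl ethynyl ketone by Sonogashira coupling, and the pyranone ring C closes last on desilylation.
- Enabling feature: the ring B phenol oxygen and its single free ortho carbon form a 1,3-C,O-bis-nucleophile (the other ortho carbon bears the prenyl group, the para carbon an iodine that later becomes the bond to C2 of ring C). C3 (CH–OH), C2 (CH–O) and the attached CMe2–OH carbon of the dihydrofuran are a 2,3-epoxy aldehyde in disguise: aldehyde carbon = C3, epoxide CH = C2, epoxide oxygen = tertiary OH.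
- Stereochemistry: C2 comes from a Sharpless epoxide and is inverted once in the ring closure; C3 comes from chelation-controlled addition to the epoxy aldehyde; both are carried unchanged to the end.

Key step: step 4

Remark: the target descriptors are read as (2S,3S), that is, the C3 hydroxyl trans to the C2 hydroxyisopropyl group; 4-iodophenol, prenyl bromide, prenol, 2,4,6-trihydroxybenzaldehyde and ethynylmagnesium bromide are taken as commercial.

**Route**

Step 1
Reactants: 1 4-iodophenol; 2 prenyl bromide (1-bromo-3-methylbut-2-ene)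
Product: 3 4-iodo-2-(3-methylbut-2-en-1-yl)phenol
Conditions: NaH (1.05 equiv), toluene, 0 °C to rt; then 2 (1.0 equiv), rt
Reagents that add atoms: none
Why: ortho-C-alkylation of a sodium phenoxide contact ion pair in a non-polar solvent, which favours C- over O-alkylation, with the para position blocked by iodine so that only ortho-prenylation can occur.

Step 2
Reactants: 4 prenol (3-methylbut-2-en-1-ol)
Product: 5 [(2R)-3,3-dimethyloxiran-2-yl]methanol
Conditions: Ti(Oi-Pr)4 (5 mol %), D-(−)-diisopropyl tartrate (6 mol %), t-BuOOH (anhydrous, isooctane), 4 Å molecular sieves, CH2Cl2, −20 °C; non-aqueous work-up, distillation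
Reagents that add atoms: tert-butyl hydroperoxide, CC(C)(C)OO
Why: Sharpless asymmetric epoxidation of a primary allylic alcohol, in which the D-(−)-tartrate ligand should deliver oxygen to the face that gives the (R)-epoxy alcohol, the antipode of the (S)-product expected from L-(+)-tartrate.

Step 3
Reactants: 5 [(2R)-3,3-dimethyloxiran-2-yl]methanol
Product: 6 (2S)-3,3-dimethyloxirane-2-carbaldehyde
Conditions: TEMPO (10 mol %), PhI(OAc)2 (1.1 equiv), CH2Cl2, 0 °C to rt; short-path distillation, used as a CH2Cl2 solution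
Reagents that add atoms: none
Why: oxoammonium (TEMPO/PhI(OAc)2) oxidation of a primary alcohol to the aldehyde under near-neutral conditions that the epoxide should tolerate; the stereocentre is untouched and only its descriptor changes from R to S by the priority switch.

Step 4
Reactants: 3 4-iodo-2-(3-methylbut-2-en-1-yl)phenol; 6 (2S)-3,3-dimethyloxirane-2-carbaldehyde
Product: 8 (2S,3S)-2-(2-hydroxypropan-2-yl)-5-iodo-7-(3-methylbut-2-en-1-yl)-2,3-dihydro-1-benzofuran-3-ol, via syn-epoxy alcohol 7 (not isolated)
Conditions: 3, MeMgCl (1.0 equiv), THF, 0 °C; solvent exchanged for CH2Cl2; 6 (1.2 equiv), −40 to 0 °C; then K2CO3 (2 equiv), MeOH, 0 °C to rt; aq. NH4Cl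
Reagents that add atoms: none
Why: Proposed new method: the chloromagnesium phenoxide of 3 binds the aldehyde oxygen of 6 and delivers its only free ortho carbon to the carbonyl carbon through a six-membered transition state (an aromatic aldol, ortho-hydroxyalkylation of a metal phenoxide), rearomatisation gives the phenol epoxy alcohol 7, and potassium carbonate in methanol then frees the phenoxide (the only acid it can deprotonate), which opens the epoxide at its CH carbon by SN2 attack. The closest known reaction types are the chelation-controlled ortho-hydroxyalkylation of magnesium phenoxides with alpha-alkoxy aldehydes and the base-mediated annulation of resorcinol-type phenoxides with 2,3-epoxy aldehydes, neither of which has been run as a magnesium-controlled, enantiospecific sequence on a deactivated monohydric 4-halophenol. The dihydrofuran ring closes in the 5-exo-tet mode, which under basic, Lewis-acid-poor conditions should beat the 6-endo opening at the tertiary carbon that would give a chromane. C3 is set in the C–C bond formation: magnesium chelates the aldehyde and epoxide oxygens in the non-coordinating solvent, so the aryl carbon attacks the carbonyl face opposite the gem-dimethyl carbon (Cram chelate sense, not Felkin–Anh) and should give the (S)-carbinol syn to the epoxide oxygen, while C2 comes from the epoxide CH of 6 with inversion, and syn epoxy alcohol plus one inversion gives the trans-(2S,3S) ring. Site selectivity is fixed by the substrate, since the para carbon bears iodine and the second ortho carbon bears the prenyl group; C- over O-attack on the aldehyde is secured by the tight magnesium phenoxide, and halide opening of the epoxide is avoided by the chloride counter-ion and the low temperature.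

Step 5
Reactants: 9 2,4,6-trihydroxybenzaldehyde
Product: 10 2,4,6-tris(tert-butyldimethylsilyloxy)benzaldehyde
Conditions: TBSCl (3.6 equiv), imidazole (7 equiv), DMF, rt to 40 °C
Reagents that add atoms: tert-butyldimethylsilyl chloride, CC(C)(C)[Si](C)(C)Cl
Why: imidazole-promoted silylation of phenols, giving ring A ethers that should survive Grignard addition, MnO2 and Sonogashira conditions and fall to fluoride at the end.

Step 6
Reactants: 10 2,4,6-tris(tert-butyldimethylsilyloxy)benzaldehyde; 11 ethynylmagnesium bromide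
Product: 12 (±)-1-[2,4,6-tris(tert-butyldimethylsilyloxy)phenyl]prop-2-yn-1-ol
Conditions: 11 (1.3 equiv, 0.5 M in THF), THF, −78 to −20 °C; aq. NH4Cl at −20 °C
Reagents that add atoms: none
Why: Grignard 1,2-addition of an alkynyl nucleophile to an aromatic aldehyde, where the magnesium counter-ion and the cold quench should suppress silyl migration from the ortho silyl ether to the alkoxide; the racemic carbinol centre is removed in the next step.

Step 7
Reactants: 12 (±)-1-[2,4,6-tris(tert-butyldimethylsilyloxy)phenyl]prop-2-yn-1-ol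
Product: 13 1-[2,4,6-tris(tert-butyldimethylsilyloxy)phenyl]prop-2-yn-1-one
Conditions: MnO2 (activated, excess), CH2Cl2, rt
Reagents that add atoms: none
Why: MnO2 oxidation of a doubly activated (benzylic and propargylic) alcohol under neutral heterogeneous conditions that leave the aryl silyl ethers and the base-sensitive terminal ynone intact.

Step 8
Reactants: 8 (2S,3S)-2-(2-hydroxypropan-2-yl)-5-iodo-7-(3-methylbut-2-en-1-yl)-2,3-dihydro-1-benzofuran-3-ol; 13 1-[2,4,6-tris(tert-butyldimethylsilyloxy)phenyl]prop-2-yn-1-one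
Product: 14 3-[(2S,3S)-3-hydroxy-2-(2-hydroxypropan-2-yl)-7-(3-methylbut-2-en-1-yl)-2,3-dihydro-1-benzofuran-5-yl]-1-[2,4,6-tris(tert-butyldimethylsilyloxy)phenyl]prop-2-yn-1-one
Conditions: PdCl2(PPh3)2 (3 mol %), CuI (6 mol %), Et3N (2 equiv), degassed THF, rt; 13 (1.3 equiv) added slowly
Reagents that add atoms: none
Why: Sonogashira coupling of an aryl iodide with a terminal alkynyl ketone, which should run at room temperature, tolerate both free hydroxyls, and, with a tertiary amine, slow addition and exclusion of oxygen, outpace amine conjugate addition and Glaser dimerisation of the ynone.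

Step 9
Reactants: 14 3-[(2S,3S)-3-hydroxy-2-(2-hydroxypropan-2-yl)-7-(3-methylbut-2-en-1-yl)-2,3-dihydro-1-benzofuran-5-yl]-1-[2,4,6-tris(tert-butyldimethylsilyloxy)phenyl]prop-2-yn-1-one
Product: 16 5,7-dihydroxy-2-[(2S,3S)-3-hydroxy-2-(2-hydroxypropan-2-yl)-7-(3-methylbut-2-en-1-yl)-2,3-dihydro-1-benzofuran-5-yl]-4H-chromen-4-one, via triphenol ynone 15 (not isolated)
Conditions: KF (spray-dried, 6 equiv), 18-crown-6 (cat.), DMF, rt to 40 °C; then AcOH
Reagents that add atoms: none
Why: fluoride desilylation should free the ring A phenoxides, and an ortho phenoxide then adds to the ynone by 6-endo-dig oxa-Michael cyclisation (the aprotic medium favours this conjugate mode over the 5-exo-dig closure to an aurone); either ortho oxygen of the symmetric ring gives the same 5,7-dihydroxychromone and the two stereocentres are not touched.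

**Compound list**

1 | 4-iodophenol | Oc1ccc(I)cc1 | starting material
2 | prenyl bromide (1-bromo-3-methylbut-2-ene) | CC(C)=CCBr | starting material
3 | 4-iodo-2-(3-methylbut-2-en-1-yl)phenol | CC(C)=CCc1cc(I)ccc1O | intermediate
4 | prenol (3-methylbut-2-en-1-ol) | CC(C)=CCO | starting material
5 | [(2R)-3,3-dimethyloxiran-2-yl]methanol | OC[C@H]1OC1(C)C | intermediate
6 | (2S)-3,3-dimethyloxirane-2-carbaldehyde | O=C[C@H]1OC1(C)C | intermediate
7 | 2-{(S)-[(2R)-3,3-dimethyloxiran-2-yl](hydroxy)methyl}-4-iodo-6-(3-methylbut-2-en-1-yl)phenol (present as its magnesium salt, not isolated) | CC(C)=CCc1cc(I)cc([C@H](O)[C@H]2OC2(C)C)c1O | intermediate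
8 | (2S,3S)-2-(2-hydroxypropan-2-yl)-5-iodo-7-(3-methylbut-2-en-1-yl)-2,3-dihydro-1-benzofuran-3-ol | CC(C)=CCc1cc(I)cc2c1O[C@H](C(C)(C)O)[C@H]2O | intermediate
9 | 2,4,6-trihydroxybenzaldehyde | O=Cc1c(O)cc(O)cc1O | starting material
10 | 2,4,6-tris(tert-butyldimethylsilyloxy)benzaldehyde | O=Cc1c(O[Si](C)(C)C(C)(C)C)cc(O[Si](C)(C)C(C)(C)C)cc1O[Si](C)(C)C(C)(C)C | intermediate
11 | ethynylmagnesium bromide | C#C[Mg]Br | starting material
12 | (±)-1-[2,4,6-tris(tert-butyldimethylsilyloxy)phenyl]prop-2-yn-1-ol | C#CC(O)c1c(O[Si](C)(C)C(C)(C)C)cc(O[Si](C)(C)C(C)(C)C)cc1O[Si](C)(C)C(C)(C)C | intermediate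
13 | 1-[2,4,6-tris(tert-butyldimethylsilyloxy)phenyl]prop-2-yn-1-one | C#CC(=O)c1c(O[Si](C)(C)C(C)(C)C)cc(O[Si](C)(C)C(C)(C)C)cc1O[Si](C)(C)C(C)(C)C | intermediate
14 | 3-[(2S,3S)-3-hydroxy-2-(2-hydroxypropan-2-yl)-7-(3-methylbut-2-en-1-yl)-2,3-dihydro-1-benzofuran-5-yl]-1-[2,4,6-tris(tert-butyldimethylsilyloxy)phenyl]prop-2-yn-1-one | CC(C)=CCc1cc(C#CC(=O)c3c(O[Si](C)(C)C(C)(C)C)cc(O[Si](C)(C)C(C)(C)C)cc3O[Si](C)(C)C(C)(C)C)cc2c1O[C@H](C(C)(C)O)[C@H]2O | intermediate
15 | 3-[(2S,3S)-3-hydroxy-2-(2-hydroxypropan-2-yl)-7-(3-methylbut-2-en-1-yl)-2,3-dihydro-1-benzofuran-5-yl]-1-(2,4,6-trihydroxyphenyl)prop-2-yn-1-one (present as its potassium phenoxide, not isolated) | CC(C)=CCc1cc(C#CC(=O)c3c(O)cc(O)cc3O)cc2c1O[C@H](C(C)(C)O)[C@H]2O | intermediate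
16 | 5,7-dihydroxy-2-[(2S,3S)-3-hydroxy-2-(2-hydroxypropan-2-yl)-7-(3-methylbut-2-en-1-yl)-2,3-dihydro-1-benzofuran-5-yl]-4H-chromen-4-one | CC(C)=CCc1cc(-c2cc(=O)c3c(O)cc(O)cc3o2)cc2c1O[C@H](C(C)(C)O)[C@H]2O | target

**Totals**

Total step count: 9. Longest linear sequence: 5 steps (steps 5, 6, 7, 8, 9; the branch through steps 2, 3, 4, 8, 9 is equally long).

**Steps most likely to fail**

1. Step 4. The deactivated iodophenoxide may add to the aldehyde too slowly, or with poor facial selectivity through the non-chelated Felkin–Anh mode that leads to the cis ring, or the epoxide may open in the 6-endo sense. The fallback uses known chemistry, sets out from 3 and comes back at 8. Magnesium-mediated ortho-formylation of 3 (MgCl2, Et3N, paraformaldehyde, MeCN, reflux) should give 2-hydroxy-5-iodo-3-(3-methylbut-2-en-1-yl)benzaldehyde F1. O-Alkylation with chloroacetone (K2CO3, acetone, rt, stopped before Rap–Stoermer condensation sets in) should give 5-iodo-3-(3-methylbut-2-en-1-yl)-2-(2-oxopropoxy)benzaldehyde F2. An (S)-proline-catalysed intramolecular 5-enolexo aldol reaction (DMF, rt; the antipodal catalyst is at hand should the sense prove opposite) should give the cis ketol 1-[(2S,3R)-3-hydroxy-5-iodo-7-(3-methylbut-2-en-1-yl)-2,3-dihydro-1-benzofuran-2-yl]ethan-1-one F3. Addition of MeMgBr/CeCl3 (THF, −78 °C) to the ketone should give the cis diol (2S,3R)-2-(2-hydroxypropan-2-yl)-5-iodo-7-(3-methylbut-2-en-1-yl)-2,3-dihydro-1-benzofuran-3-ol F4. Mitsunobu inversion at the benzylic carbinol (4-nitrobenzoic acid, PPh3, DIAD, THF, 0 °C) should give (2S,3S)-2-(2-hydroxypropan-2-yl)-5-iodo-7-(3-methylbut-2-en-1-yl)-2,3-dihydro-1-benzofuran-3-yl 4-nitrobenzoate F5, and methanolysis (K2CO3, MeOH) returns 8.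

2. Step 8. The terminal ynone 13 may be consumed by base-induced oligomerisation, amine conjugate addition or Glaser dimerisation faster than it cross-couples. The fallback couples at the alcohol oxidation level, sets out from 8 and 12 and comes back at 14. Sonogashira coupling of 8 with the propargylic alcohol 12 (PdCl2(PPh3)2, CuI, Et3N, THF) should give 3-[(2S,3S)-3-hydroxy-2-(2-hydroxypropan-2-yl)-7-(3-methylbut-2-en-1-yl)-2,3-dihydro-1-benzofuran-5-yl]-1-[2,4,6-tris(tert-butyldimethylsilyloxy)phenyl]prop-2-yn-1-ol F6 as a mixture of carbinol epimers. MnO2 in CH2Cl2 should then oxidise the doubly activated carbinol in preference to the ring B benzylic alcohol, returning 14.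

3. Step 9. The phenoxide may close in the 5-exo-dig mode to an aurone, or the electron-rich triphenoxide may cyclise incompletely. The fallback uses an amine relay, sets out from 14 and comes back at 16. Conjugate addition of Et2NH to the ynone (EtOH/THF, rt) should give the enaminone 3-(diethylamino)-3-[(2S,3S)-3-hydroxy-2-(2-hydroxypropan-2-yl)-7-(3-methylbut-2-en-1-yl)-2,3-dihydro-1-benzofuran-5-yl]-1-[2,4,6-tris(tert-butyldimethylsilyloxy)phenyl]prop-2-en-1-one F7. Fluoride desilylation (KF, 18-crown-6, DMF, then AcOH) then lets an ortho phenoxide displace diethylamine by addition–elimination, which can only form the six-membered pyranone, giving 16.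

**Further compounds**

F1 | step 4 | 2-hydroxy-5-iodo-3-(3-methylbut-2-en-1-yl)benzaldehyde | CC(C)=CCc1cc(I)cc(C=O)c1O
F2 | step 4 | 5-iodo-3-(3-methylbut-2-en-1-yl)-2-(2-oxopropoxy)benzaldehyde | CC(C)=CCc1cc(I)cc(C=O)c1OCC(C)=O
F3 | step 4 | 1-[(2S,3R)-3-hydroxy-5-iodo-7-(3-methylbut-2-en-1-yl)-2,3-dihydro-1-benzofuran-2-yl]ethan-1-one | CC(C)=CCc1cc(I)cc2c1O[C@H](C(C)=O)[C@@H]2O
F4 | step 4 | (2S,3R)-2-(2-hydroxypropan-2-yl)-5-iodo-7-(3-methylbut-2-en-1-yl)-2,3-dihydro-1-benzofuran-3-ol | CC(C)=CCc1cc(I)cc2c1O[C@H](C(C)(C)O)[C@@H]2O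
F5 | step 4 | (2S,3S)-2-(2-hydroxypropan-2-yl)-5-iodo-7-(3-methylbut-2-en-1-yl)-2,3-dihydro-1-benzofuran-3-yl 4-nitrobenzoate | CC(C)=CCc1cc(I)cc2c1O[C@H](C(C)(C)O)[C@H]2OC(=O)c1ccc(cc1)[N+](=O)[O-]
F6 | step 8 | 3-[(2S,3S)-3-hydroxy-2-(2-hydroxypropan-2-yl)-7-(3-methylbut-2-en-1-yl)-2,3-dihydro-1-benzofuran-5-yl]-1-[2,4,6-tris(tert-butyldimethylsilyloxy)phenyl]prop-2-yn-1-ol | CC(C)=CCc1cc(C#CC(O)c3c(O[Si](C)(C)C(C)(C)C)cc(O[Si](C)(C)C(C)(C)C)cc3O[Si](C)(C)C(C)(C)C)cc2c1O[C@H](C(C)(C)O)[C@H]2O
F7 | step 9 | 3-(diethylamino)-3-[(2S,3S)-3-hydroxy-2-(2-hydroxypropan-2-yl)-7-(3-methylbut-2-en-1-yl)-2,3-dihydro-1-benzofuran-5-yl]-1-[2,4,6-tris(tert-butyldimethylsilyloxy)phenyl]prop-2-en-1-one | CC(C)=CCc1cc(C(N(CC)CC)=CC(=O)c3c(O[Si](C)(C)C(C)(C)C)cc(O[Si](C)(C)C(C)(C)C)cc3O[Si](C)(C)C(C)(C)C)cc2c1O[C@H](C(C)(C)O)[C@H]2O
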